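**Retrosynthetic overview**

1. Ring numbering: C1 = ring ketone carbon, C2 = acyl-bearing carbon, C3/C5 = enol carbons, C4 = prenyl-bearing carbon, C6 = quaternary C(OMe)(prenyl) stereocentre. Enabling feature: C2 is the central carbon of a β-triketone (C1=O, C3–O, exocyclic C=O), so it is a ready carbanion, and C1 is an acyl carbon on C6. C1–C2 is therefore a Claisen (Dieckmann) bond, and C5–C6–C1 is a 2-methoxy-2-prenylmalonyl unit.
2. 12 ⇒ 11: the phenethyl ketone is carried as a styryl ketone. This extra unsaturation leaves the diketone partner with one γ-enolisable position only and is removed last by hydrogenation.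
3. 11 ⇒ one-pot union of three components: the dianion of cinnamoylacetone 3, prenyl bromide 5 and malonyl chloride ester 8. The C4–CH2 (prenyl) bond forms first, then C4–C5, then the only ring is closed at C1–C2.
4. 8 ⇒ 7 ⇒ 6 (from 4 + 5): the C6 stereocentre comes from enzymatic desymmetrisation of a prochiral malonate and is carried into the ring by the COCl/CO2Me differentiation. 3 comes from benzaldehyde and acetylacetone.

Key step: step 5

Assumption: the esterase is taken to give the (2S)-half-ester 7 from 6; the descriptor changes to (R) in 8 only because COCl outranks CO2Me, not because the geometry changes.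

**Step 1**
Reactants: 1 benzaldehyde; 2 pentane-2,4-dione
Product: 3 (5E)-6-phenylhex-5-ene-2,4-dione
Conditions: 2 (3 equiv), B2O3, B(OBu)3, n-BuNH2 (cat.), EtOAc, 70 °C; then 0.4 M HCl, 60 °C
Reagents that add atoms: none
Why: In the boron chelate of 2 the central carbon is masked, so the amine-catalysed aldol condensation (Knoevenagel-type) takes place at a terminal methyl group and dehydration gives the conjugated E-alkene, while the excess of 2 suppresses a second condensation.

**Step 2**
Reactants: 4 dimethyl 2-methoxypropanedioate; 5 1-bromo-3-methylbut-2-ene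
Product: 6 dimethyl 2-methoxy-2-(3-methylbut-2-en-1-yl)propanedioate
Conditions: NaH (1.1 equiv), THF, 0 °C; then 5, 0 °C to rt
Reagents that add atoms: none
Why: Malonic ester alkylation, in which the sodium enolate of the α-alkoxymalonate displaces the primary allylic bromide by SN2 at the unsubstituted terminus and gives the prochiral quaternary carbon.

**Step 3**
Reactants: 6 dimethyl 2-methoxy-2-(3-methylbut-2-en-1-yl)propanedioate
Product: 7 (2S)-2-methoxy-2-(methoxycarbonyl)-5-methylhex-4-enoic acid
Conditions: pig liver esterase, sodium phosphate buffer pH 7.5, DMSO (10 vol %), rt; then acidification to pH 3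
Reagents that add atoms: water, O
Why: Enzymatic desymmetrisation (enantiotopic-group-selective ester hydrolysis) of a prochiral 2,2-disubstituted malonate, in which the chiral active site selects one of the two CO2Me groups and so sets the quaternary stereocentre, and which should stop at the monoacid because the carboxylate is a poor substrate.

**Step 4**
Reactants: 7 (2S)-2-methoxy-2-(methoxycarbonyl)-5-methylhex-4-enoic acid
Product: 8 methyl (2R)-2-(chlorocarbonyl)-2-methoxy-5-methylhex-4-enoate
Conditions: 1-chloro-N,N,2-trimethylprop-1-en-1-amine (1.2 equiv), CH2Cl2, 0 °C to rt; used crude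
Reagents that add atoms: 1-chloro-N,N,2-trimethylprop-1-en-1-amine, CC(C)=C(Cl)N(C)C
Why: Acid chloride formation with an α-chloroenamine under neutral conditions, which frees no HCl that could add to the trisubstituted alkene, at a stereocentre that has no α-hydrogen and so can neither epimerise nor form a ketene.

**Step 5**
Reactants: 3 (5E)-6-phenylhex-5-ene-2,4-dione; 5 1-bromo-3-methylbut-2-ene; 8 methyl (2R)-2-(chlorocarbonyl)-2-methoxy-5-methylhex-4-enoate
Product: 11 (6S)-3,5-dihydroxy-6-methoxy-4,6-bis(3-methylbut-2-en-1-yl)-2-[(2E)-3-phenylprop-2-enoyl]cyclohexa-2,4-dien-1-one, via diketone enolate 9 (not isolated), via open-chain triketo ester 10 (not isolated)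
Conditions: 3 (2.1 equiv), LiN(iPr)2 (4.2 equiv), THF, −78 to 0 °C; 5 (2.0 equiv), −78 to 0 °C; LiN(iPr)2 (2.0 equiv), −78 to 0 °C; 8 (1.0 equiv), −78 °C to rt; aq. citric acid
Reagents that add atoms: none
Why: The dianion of 3 can form only at the methyl group, because the styryl side carries no γ-hydrogen, so 5 alkylates that carbon (SN2) to give the enolate of 9, and the next equivalent of LiN(iPr)2 again finds C6 of 9 as the only position to deprotonate. This γ-carbanion attacks the COCl group of 8 at −78 °C, far faster than the methyl ester, and proton transfer from the new C4–H to the second equivalent of dianion gives the dianion of 10, in which the styryl ketone is part of an enolate and so is switched off as a Michael acceptor. On warming, C6 of 10, the central carbon of the C5/C7 β-diketone, attacks the C1 ester in a 6-exo-trig Dieckmann (intramolecular Claisen) closure that forms the ring C1–C2 bond; methoxide leaves and the doubly deprotonated β-triketone 11 is the thermodynamic sink. The closest known reaction types are the γ-alkylation and γ-acylation of 1,3-diketone dianions and the Claisen cyclisation of 3,5,7-triketo esters to acylphloroglucinols. No stereocentre is formed: ring C6 comes from 8, and because its configuration is defined only by which malonyl carbonyl becomes C5 and which C1, the reactivity gap between COCl (attacked first, between molecules) and CO2Me (attacked second, within the molecule) is what secures the enantiomeric purity. Carbon-over-oxygen selectivity is needed in both acylations and is secured by the hard γ-carbanion in the first and, in the second, by reversibility, since an O-cyclised enol lactone would be reopened by lithium methoxide and drained to the C-acylated trione.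

**Step 6**
Reactants: 11 (6S)-3,5-dihydroxy-6-methoxy-4,6-bis(3-methylbut-2-en-1-yl)-2-[(2E)-3-phenylprop-2-enoyl]cyclohexa-2,4-dien-1-one
Product: 12 (6S)-3,5-dihydroxy-6-methoxy-4,6-bis(3-methylbut-2-en-1-yl)-2-(3-phenylpropanoyl)cyclohexa-2,4-dien-1-one
Conditions: H2 (1 atm), RhCl(PPh3)3 (10 mol %), benzene–EtOH (1:1), rt
Reagents that add atoms: none
Why: Homogeneous hydrogenation with RhCl(PPh3)3 should reduce the 1,2-disubstituted styryl C=C bond of the enone while the trisubstituted prenyl and tetrasubstituted enol double bonds are too hindered to coordinate, and the stereocentre is not involved.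

**Compound list**

1 | benzaldehyde | O=Cc1ccccc1 | starting material
2 | pentane-2,4-dione | CC(=O)CC(C)=O | starting material
3 | (5E)-6-phenylhex-5-ene-2,4-dione (cinnamoylacetone) | CC(=O)CC(=O)/C=C/c1ccccc1 | intermediate
4 | dimethyl 2-methoxypropanedioate | COC(C(=O)OC)C(=O)OC | starting material
5 | 1-bromo-3-methylbut-2-ene (prenyl bromide) | CC(C)=CCBr | starting material
6 | dimethyl 2-methoxy-2-(3-methylbut-2-en-1-yl)propanedioate | COC(=O)C(CC=C(C)C)(OC)C(=O)OC | intermediate
7 | (2S)-2-methoxy-2-(methoxycarbonyl)-5-methylhex-4-enoic acid | CO[C@](C(=O)O)(CC=C(C)C)C(=O)OC | intermediate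
8 | methyl (2R)-2-(chlorocarbonyl)-2-methoxy-5-methylhex-4-enoate | CO[C@](C(=O)Cl)(CC=C(C)C)C(=O)OC | intermediate
9 | (1E)-9-methyl-1-phenyldeca-1,8-diene-3,5-dione, formed as its lithium enolate and not isolated | O=C(/C=C/c1ccccc1)CC(=O)CCC=C(C)C | intermediate
10 | methyl (2S,8E)-2-methoxy-2,4-bis(3-methylbut-2-en-1-yl)-3,5,7-trioxo-9-phenylnon-8-enoate, formed as its dilithium salt (C4 epimers and enol forms) and not isolated | CO[C@](C(=O)C(CC=C(C)C)C(=O)CC(=O)/C=C/c1ccccc1)(CC=C(C)C)C(=O)OC | intermediate
11 | (6S)-3,5-dihydroxy-6-methoxy-4,6-bis(3-methylbut-2-en-1-yl)-2-[(2E)-3-phenylprop-2-enoyl]cyclohexa-2,4-dien-1-one | CO[C@]1(CC=C(C)C)C(=O)C(C(=O)/C=C/c2ccccc2)=C(O)C(CC=C(C)C)=C1O | intermediate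
12 | (6S)-3,5-dihydroxy-6-methoxy-4,6-bis(3-methylbut-2-en-1-yl)-2-(3-phenylpropanoyl)cyclohexa-2,4-dien-1-one (CNP0319461.1) | CO[C@]1(CC=C(C)C)C(=O)C(C(=O)CCc2ccccc2)=C(O)C(CC=C(C)C)=C1O | target

**Step count**

Total steps: 6. Longest linear sequence: 5 steps (4 → 6 → 7 → 8 → 11 → 12; steps 2 to 6).

**Steps most likely to fail**

Step 5. The dianion may be acylated on oxygen or quenched by proton transfer before it is acylated, it may attack the ester end of 8 (which would erode the enantiomeric purity), or the ring may close through oxygen and stay there. The fallback sets out from 3 and comes back at 11. The alkylation of the dianion of 3 with 5 is quenched and 9 is isolated. 9 is converted with Me3SiOTf and Et3N (Et2O, 0 °C) into (1E)-9-methyl-1-phenyl-3,5-bis(trimethylsilyloxy)deca-1,3,5,8-tetraene F1, which can form on the C6 side only. F1 is acylated at its terminal carbon by 8 without any base (CH2Cl2, −78 °C to rt; Mukaiyama-type acylation of a 1,3-bis-silyl dienol ether), and mild aqueous work-up should give isolated 10. 10 is then closed in a separate, equilibrating Claisen step (NaOMe, MeOH, rt) to 11.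

Step 6. The hydrogenation may lose chemoselectivity (reduction or migration of the prenyl double bonds), or the catalyst may be inhibited through chelation of rhodium by the β-triketone. The fallback sets out from 3 and comes back at 12, and it needs no late reduction. 3 is hydrogenated while no prenyl group is present (H2, Pd/C, EtOAc) to 6-phenylhexane-2,4-dione F2. Its dianion (LiN(iPr)2, 2 equiv; the methyl group is ionised in preference to the methylene group) is acylated by 8 and ring-closed as in step 5, by way of methyl (2S)-2-methoxy-2-(3-methylbut-2-en-1-yl)-3,5,7-trioxo-9-phenylnonanoate F3, to (6S)-3,5-dihydroxy-6-methoxy-6-(3-methylbut-2-en-1-yl)-2-(3-phenylpropanoyl)cyclohexa-2,4-dien-1-one F4. C-Prenylation of F4 at C4 with 5 (NaOMe, MeOH, 0 °C), the classical alkylation of acylphloroglucinol-type enolates, then gives 12.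

Step 3. The enzymatic hydrolysis may be slow or may discriminate poorly between the two ester groups, or it may favour the other one. The fallback sets out from 6 and comes back at 7. One ester group of 6 is saponified without selectivity (KOH, 1.0 equiv, MeOH, 0 °C) to rac-2-methoxy-2-(methoxycarbonyl)-5-methylhex-4-enoic acid F5. F5 is resolved by fractional crystallisation of 1-phenylethan-1-aminium (2S)-2-methoxy-2-(methoxycarbonyl)-5-methylhex-4-enoate F6 (the amine enantiomer that makes the salt of the wanted acid the less soluble one is chosen by trial), and acidification of the salt gives 7.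

**Further compounds**

F1 | step 5 | (1E)-9-methyl-1-phenyl-3,5-bis(trimethylsilyloxy)deca-1,3,5,8-tetraene (mixture of enol ether geometries) | C[Si](C)(C)OC(/C=C/c1ccccc1)=CC(O[Si](C)(C)C)=CCC=C(C)C
F2 | step 6 | 6-phenylhexane-2,4-dione | CC(=O)CC(=O)CCc1ccccc1
F3 | step 6 | methyl (2S)-2-methoxy-2-(3-methylbut-2-en-1-yl)-3,5,7-trioxo-9-phenylnonanoate | CO[C@](C(=O)CC(=O)CC(=O)CCc1ccccc1)(CC=C(C)C)C(=O)OC
F4 | step 6 | (6S)-3,5-dihydroxy-6-methoxy-6-(3-methylbut-2-en-1-yl)-2-(3-phenylpropanoyl)cyclohexa-2,4-dien-1-one | CO[C@]1(CC=C(C)C)C(=O)C(C(=O)CCc2ccccc2)=C(O)C=C1O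
F5 | step 3 | rac-2-methoxy-2-(methoxycarbonyl)-5-methylhex-4-enoic acid | COC(CC=C(C)C)(C(=O)O)C(=O)OC
F6 | step 3 | 1-phenylethan-1-aminium (2S)-2-methoxy-2-(methoxycarbonyl)-5-methylhex-4-enoate (one enantiomer of the amine, whose configuration the SMILES omits) | CO[C@](C(=O)[O-])(CC=C(C)C)C(=O)OC.CC([NH3+])c1ccccc1
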